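**Retrosynthetic overview**

1. The depside ester bond O4–C(=O) is made last. Ring A (the heptyl-bearing benzoic acid ring) enters as benzyl 2-heptyl-4,6-dihydroxybenzoate 18, and ring B as 2,4-bis(benzyloxy)-6-methylbenzoic acid 21 from orsellinic acid. Ring B is bought; ring A is the only ring that is built.
2. The strategy rests on ring A: oxygens at C4 and C6 flank an unsubstituted C5, and C3–H sits next to the heptyl-bearing C2. This is the pattern that a ketene carbon (C6) and a terminal siloxyalkyne (C5, C4) give, with O6 free and O4 silylated.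
3. Ring A is cut into diazo ketone 9 (C1, C2, C3, C6, ester and heptyl) and (triisopropylsilyloxy)ethyne 13 (C4, C5). The bonds C2–C3, C5–C6, C3–C4 and C1–C6 form in one operation.
4. 9 comes from an E-selective Wittig reaction of acyl ylide 4 with benzyl glyoxylate 6, then a detrifluoroacetylative diazo transfer. Diazomethane is avoided because the fumarate-type alkene is a dipolarophile.
5. After the annulation: desilylation at O4, acylation of O4 with 21, and hydrogenolysis of three benzyl groups.

Key step: step 7

Assumption: lithium ethynolate 12 is taken to be silylated on oxygen by i-Pr3SiOTf as its alkyl-substituted homologues are; 13 is used soon after it is made.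

**Route**

Step 1
Reactants: 1 n-octyltriphenylphosphonium bromide; 2 acetyl chloride
Product: 4 3-(triphenylphosphoranylidene)decan-2-one, via octylidenetriphenylphosphorane 3 (not isolated)
Conditions: NaN(SiMe3)2 (2 equiv per 2 equiv of 1), THF, 0 °C; then 2 (1 equiv), −78 °C → rt; filter off the phosphonium salt
Reagents that add atoms: none
Why: Deprotonation gives the non-stabilized ylide 3, which is C-acylated by acetyl chloride, and the acylphosphonium salt is deprotonated by the second equivalent of 3 (Bestmann acylation with transylidation) to give the stabilized acyl ylide that carries the heptyl group and the future C2, C3 and C6.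

Step 2
Reactants: 5 dibenzyl L-tartrate
Product: 6 benzyl glyoxylate
Conditions: H5IO6, Et2O, rt
Reagents that add atoms: none
Why: Periodate glycol cleavage of the tartrate diol gives two molecules of the glyoxylate, which is used at once because it hydrates and oligomerizes on standing.

Step 3
Reactants: 4 3-(triphenylphosphoranylidene)decan-2-one; 6 benzyl glyoxylate
Product: 7 benzyl (E)-3-acetyldec-2-enoate
Conditions: toluene, 60 °C
Reagents that add atoms: none
Why: Wittig olefination of the very electrophilic glyoxylate aldehyde with a stabilized, α-branched acyl ylide should be E-selective, placing the ester trans to the acetyl group as the later electrocyclization requires.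

Step 4
Reactants: 7 benzyl (E)-3-acetyldec-2-enoate
Product: 8 benzyl (E)-3-(4,4,4-trifluoro-3-oxobutanoyl)dec-2-enoate (used crude)
Conditions: LiN(SiMe3)2, THF, −78 °C; CF3CO2CH2CF3, −78 °C; aq. HCl work-up
Reagents that add atoms: 2,2,2-trifluoroethyl trifluoroacetate, O=C(OCC(F)(F)F)C(F)(F)F
Why: Kinetic deprotonation of the methyl ketone at −78 °C and Claisen acylation of the enolate with the trifluoroacetate ester activate the methyl group as a 1,3-diketone (first half of the Danheiser detrifluoroacetylative diazo transfer).

Step 5
Reactants: 8 benzyl (E)-3-(4,4,4-trifluoro-3-oxobutanoyl)dec-2-enoate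
Product: 9 benzyl (E)-3-(2-diazoacetyl)dec-2-enoate
Conditions: MsN3, Et3N, H2O (1 equiv), MeCN, rt; product kept cold and used promptly
Reagents that add atoms: methanesulfonyl azide, CS(=O)(=O)N=[N+]=[N-]
Why: Regitz-type diazo transfer to the activated methylene with loss of the trifluoroacetyl group onto the sulfonamide nitrogen gives the diazo ketone without diazomethane, which would add as a 1,3-dipole to the fumarate-type double bond of an acid chloride precursor.

Step 6
Reactants: 10 acetylene
Product: 13 (triisopropylsilyloxy)ethyne, via lithium acetylide 11 (not isolated), via lithium ethynolate 12 (not isolated)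
Conditions: n-BuLi, THF, −78 °C; t-BuOOLi (from t-BuOOH and LiN(SiMe3)2), THF, −78 → −20 °C; i-Pr3SiOTf, −78 → 0 °C
Reagents that add atoms: tert-butyl hydroperoxide, CC(C)(C)OO; triisopropylsilyl trifluoromethanesulfonate, CC(C)[Si](OS(=O)(=O)C(F)(F)F)(C(C)C)C(C)C
Why: Electrophilic oxygenation of the lithium acetylide by lithium tert-butyl peroxide gives the ynolate, and the hard, bulky silyl triflate silylates it on oxygen and not on carbon (Julia-type acetylide oxidation followed by ynolate O-silylation).

Step 7
Reactants: 9 benzyl (E)-3-(2-diazoacetyl)dec-2-enoate; 13 (triisopropylsilyloxy)ethyne (excess)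
Product: 17 benzyl 2-heptyl-6-hydroxy-4-(triisopropylsilyloxy)benzoate, via vinylketene 14 (not isolated), via cyclobutenone 15 (not isolated), via dienylketene 16 (not isolated)
Conditions: degassed ClCH2CH2Cl, hν (254 nm, low-pressure Hg lamp, Vycor), rt; then 80 °C
Reagents that add atoms: none
Why: Irradiation expels N2 and the alkenyl group shifts to the carbene carbon (photochemical Wolff rearrangement, new C2–C3 bond) to give vinylketene 14, whose electrophilic ketene carbon bonds to the nucleophilic unsubstituted carbon of 13 in a [2+2] cycloaddition (C5–C6 and C3–C4 bonds) to give cyclobutenone 15. On warming, 15 undergoes 4π electrocyclic opening to dienylketene 16, which closes ring A by a thermal disrotatory 6π electrocyclization between the ketene carbon and the ester-bearing alkene terminus (C1–C6 bond) and then enolizes to the phenol. The closest known reaction is the Danheiser benzannulation in its diazo ketone form with triisopropylsiloxyalkynes; the ester on the vinylketene terminus is a new substituent for it, not a new reaction type. No stereocenter is formed. The step needs regiocontrol in the [2+2] event, which the polarization of the siloxyalkyne supplies, so that the ketene oxygen becomes the free, chelated O6–H and the alkyne oxygen the silylated O4. It also needs the ester to stay away from the ketene, which the E geometry of 9 secures (ester trans to the ketenyl group, so no capture of the ketene as a 2-pyranone).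

Step 8
Reactants: 17 benzyl 2-heptyl-6-hydroxy-4-(triisopropylsilyloxy)benzoate
Product: 18 benzyl 2-heptyl-4,6-dihydroxybenzoate
Conditions: Bu4NF, AcOH, THF, 0 °C
Reagents that add atoms: none
Why: Buffered fluoride cleaves the aryl silyl ether and leaves the benzyl ester untouched (desilylation), giving the resorcinol in which O6–H is hydrogen-bonded to the ester carbonyl and O4–H is free.

Step 9
Reactants: 19 orsellinic acid (2,4-dihydroxy-6-methylbenzoic acid)
Product: 20 benzyl 2,4-bis(benzyloxy)-6-methylbenzoate
Conditions: BnBr, K2CO3, DMF, rt → 60 °C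
Reagents that add atoms: benzyl bromide, BrCc1ccccc1
Why: Williamson alkylation of the carboxylate and both phenoxides, with the carboxylate alkylated at room temperature before warming so that the decarboxylation-prone free acid is consumed early.

Step 10
Reactants: 20 benzyl 2,4-bis(benzyloxy)-6-methylbenzoate
Product: 21 2,4-bis(benzyloxy)-6-methylbenzoic acid
Conditions: KOH, DMSO–H2O, 90 °C; then aq. HCl
Reagents that add atoms: potassium hydroxide, [K+].[OH-]
Why: Saponification of the hindered benzoate in hot aqueous DMSO, to which the benzyl ethers are inert.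

Step 11
Reactants: 18 benzyl 2-heptyl-4,6-dihydroxybenzoate; 21 2,4-bis(benzyloxy)-6-methylbenzoic acid
Product: 23 benzyl 4-{[2,4-bis(benzyloxy)-6-methylbenzoyl]oxy}-2-heptyl-6-hydroxybenzoate, via mixed anhydride 22 (not isolated)
Conditions: (CF3CO)2O, toluene, rt
Reagents that add atoms: none
Why: The acid forms mixed anhydride 22, which transfers the electron-rich, acylium-like aroyl group to the free O4–H of 18 while the hydrogen-bonded O6–H does not react (trifluoroacetic anhydride-mediated depside esterification).

Step 12
Reactants: 23 benzyl 4-{[2,4-bis(benzyloxy)-6-methylbenzoyl]oxy}-2-heptyl-6-hydroxybenzoate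
Product: 24 4-[(2,4-dihydroxy-6-methylbenzoyl)oxy]-2-heptyl-6-hydroxybenzoic acid (target)
Conditions: H2 (1 atm), 10% Pd/C, EtOAc, rt
Reagents that add atoms: none
Why: Hydrogenolysis of the benzyl ester and both benzyl ethers over Pd/C leaves the aryl ester link of the depside and the arenes untouched and gives the target.

**Compound list**

1 | n-octyltriphenylphosphonium bromide | CCCCCCCC[P+](c1ccccc1)(c1ccccc1)c1ccccc1.[Br-] | starting material
2 | acetyl chloride | CC(=O)Cl | starting material
3 | octylidenetriphenylphosphorane | CCCCCCCC=P(c1ccccc1)(c1ccccc1)c1ccccc1 | intermediate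
4 | 3-(triphenylphosphoranylidene)decan-2-one | CCCCCCCC(C(C)=O)=P(c1ccccc1)(c1ccccc1)c1ccccc1 | intermediate
5 | dibenzyl L-tartrate, (2R,3R) | O=C(OCc1ccccc1)[C@H](O)[C@@H](O)C(=O)OCc1ccccc1 | starting material
6 | benzyl glyoxylate | O=CC(=O)OCc1ccccc1 | intermediate
7 | benzyl (E)-3-acetyldec-2-enoate (ester trans to acetyl) | CCCCCCC/C(C(C)=O)=C\C(=O)OCc1ccccc1 | intermediate
8 | benzyl (E)-3-(4,4,4-trifluoro-3-oxobutanoyl)dec-2-enoate | CCCCCCC/C(C(=O)CC(=O)C(F)(F)F)=C\C(=O)OCc1ccccc1 | intermediate
9 | benzyl (E)-3-(2-diazoacetyl)dec-2-enoate | CCCCCCC/C(C(=O)C=[N+]=[N-])=C\C(=O)OCc1ccccc1 | intermediate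
10 | acetylene | C#C | starting material
11 | lithium acetylide | [Li]C#C | intermediate
12 | lithium ethynolate | [Li]OC#C | intermediate
13 | (triisopropylsilyloxy)ethyne | C#CO[Si](C(C)C)(C(C)C)C(C)C | intermediate
14 | benzyl (2E)-3-heptyl-5-oxopenta-2,4-dienoate (vinylketene) | CCCCCCC/C(C=C=O)=C\C(=O)OCc1ccccc1 | intermediate
15 | benzyl (E)-3-[4-oxo-2-(triisopropylsilyloxy)cyclobut-2-en-1-yl]dec-2-enoate (racemic at the ring carbon) | CCCCCCC/C(C1C(=O)C=C1O[Si](C(C)C)(C(C)C)C(C)C)=C\C(=O)OCc1ccccc1 | intermediate
16 | benzyl (2E,4E)-3-heptyl-7-oxo-5-(triisopropylsilyloxy)hepta-2,4,6-trienoate (dienylketene) | CCCCCCC/C(=C\C(=O)OCc1ccccc1)/C=C(/O[Si](C(C)C)(C(C)C)C(C)C)\C=C=O | intermediate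
17 | benzyl 2-heptyl-6-hydroxy-4-(triisopropylsilyloxy)benzoate | CCCCCCCc1cc(O[Si](C(C)C)(C(C)C)C(C)C)cc(O)c1C(=O)OCc1ccccc1 | intermediate
18 | benzyl 2-heptyl-4,6-dihydroxybenzoate | CCCCCCCc1cc(O)cc(O)c1C(=O)OCc1ccccc1 | intermediate
19 | orsellinic acid (2,4-dihydroxy-6-methylbenzoic acid) | Cc1cc(O)cc(O)c1C(=O)O | starting material
20 | benzyl 2,4-bis(benzyloxy)-6-methylbenzoate | Cc1cc(OCc2ccccc2)cc(OCc2ccccc2)c1C(=O)OCc1ccccc1 | intermediate
21 | 2,4-bis(benzyloxy)-6-methylbenzoic acid | Cc1cc(OCc2ccccc2)cc(OCc2ccccc2)c1C(=O)O | intermediate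
22 | 2,4-bis(benzyloxy)-6-methylbenzoic trifluoroacetic anhydride | Cc1cc(OCc2ccccc2)cc(OCc2ccccc2)c1C(=O)OC(=O)C(F)(F)F | intermediate
23 | benzyl 4-{[2,4-bis(benzyloxy)-6-methylbenzoyl]oxy}-2-heptyl-6-hydroxybenzoate | CCCCCCCc1cc(OC(=O)c2c(C)cc(OCc3ccccc3)cc2OCc2ccccc2)cc(O)c1C(=O)OCc1ccccc1 | intermediate
24 | 4-[(2,4-dihydroxy-6-methylbenzoyl)oxy]-2-heptyl-6-hydroxybenzoic acid | CCCCCCCc1cc(OC(=O)c2c(C)cc(O)cc2O)cc(O)c1C(=O)O | target

**Step count**

Total steps: 12. Longest linear sequence: 8 steps (1, 3, 4, 5, 7, 8, 11, 12).

**Steps most likely to fail**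

Step 7. Under 254 nm light the enoate double bond of 9 or 14 may isomerize to the Z form, after which the ester carbonyl can capture the ketene. The electron-poor vinylketene may also oligomerize before it meets 13, or the cyclobutenone may convert incompletely on warming. The fallback sets out from 13 and comes back at 18. It uses the thermal cyclobutenone form of the annulation without the ester and adds the carboxyl group afterwards.
- 1-Nonyne and dichloroketene (Cl3CCOCl, Zn(Cu) couple, Et2O) should give 4,4-dichloro-3-heptylcyclobut-2-en-1-one F1.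
- Zn, AcOH and TMEDA in EtOH should reduce it to 3-heptylcyclobut-2-en-1-one F2.
- Heating F2 with 13 in toluene at 80 °C should give 3-heptyl-5-(triisopropylsilyloxy)phenol F3.
- Bu4NF in THF should give 5-heptylbenzene-1,3-diol F4.
- Carboxylation with CH3OMgOCO2CH3 in DMF at 120 °C and acidification should place the carboxyl group ortho to a hydroxyl and next to the alkyl chain, as with other 5-alkylresorcinols, giving 2-heptyl-4,6-dihydroxybenzoic acid F5.
- BnBr and KHCO3 in DMF should alkylate only the carboxylate and give 18.

Step 6. Lithium acetylide may disproportionate before oxygen transfer, the ynolate may be silylated on carbon to give a silylketene, and the volatile, acid-sensitive product may be lost on isolation. The fallback sets out from 9 and comes back at 18. It replaces the silyl ynol ether by a tert-butyl ynol ether, whose parent is made by elimination chemistry.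
- KOt-Bu and trichloroethylene in THF should give (E)-1,2-dichlorovinyl tert-butyl ether F6.
- n-BuLi (2 equiv) at −78 °C, then MeOH, should give tert-butoxyethyne F7.
- Irradiation of 9 with F7 as in step 7, with the excess ynol ether removed in vacuum before warming to 80 °C, should give benzyl 4-tert-butoxy-2-heptyl-6-hydroxybenzoate F8.
- CF3CO2H in CH2Cl2 at 0 °C should cleave the aryl tert-butyl ether and leave the benzyl ester, giving 18, so step 8 is not needed.

Step 4. The lithium enolate of 7 may add in conjugate fashion to the doubly activated alkene of a second molecule, or deprotonation at the γ-position may scramble the alkene geometry. The fallback sets out from 6 and comes back at 9. It installs the diazo ketone before the alkene, so that neither a strong base nor diazomethane meets the fumarate-type double bond.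
- Triethyl phosphonoacetate, NaH and 1-bromoheptane in DMF should give ethyl 2-(diethoxyphosphoryl)nonanoate F9.
- NaOH in aqueous EtOH, then acid, should give 2-(diethoxyphosphoryl)nonanoic acid F10.
- (COCl)2 with catalytic DMF in CH2Cl2 should give 2-(diethoxyphosphoryl)nonanoyl chloride F11.
- Excess CH2N2 in Et2O at 0 °C should give diethyl (1-diazo-2-oxodecan-3-yl)phosphonate F12.
- Horner–Wadsworth–Emmons olefination of 6 with F12 (LiCl, i-Pr2NEt, MeCN, rt) should give 9, with the E isomer separated by chromatography if needed.

**Further compounds**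

F1 | step 7 | 4,4-dichloro-3-heptylcyclobut-2-en-1-one | CCCCCCCC1=CC(=O)C1(Cl)Cl
F2 | step 7 | 3-heptylcyclobut-2-en-1-one | CCCCCCCC1=CC(=O)C1
F3 | step 7 | 3-heptyl-5-(triisopropylsilyloxy)phenol | CCCCCCCc1cc(O)cc(O[Si](C(C)C)(C(C)C)C(C)C)c1
F4 | step 7 | 5-heptylbenzene-1,3-diol | CCCCCCCc1cc(O)cc(O)c1
F5 | step 7 | 2-heptyl-4,6-dihydroxybenzoic acid | CCCCCCCc1cc(O)cc(O)c1C(=O)O
F6 | step 6 | (E)-1,2-dichlorovinyl tert-butyl ether | CC(C)(C)O/C(Cl)=C\Cl
F7 | step 6 | tert-butoxyethyne | CC(C)(C)OC#C
F8 | step 6 | benzyl 4-tert-butoxy-2-heptyl-6-hydroxybenzoate | CCCCCCCc1cc(OC(C)(C)C)cc(O)c1C(=O)OCc1ccccc1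
F9 | step 4 | ethyl 2-(diethoxyphosphoryl)nonanoate | CCCCCCCC(C(=O)OCC)P(=O)(OCC)OCC
F10 | step 4 | 2-(diethoxyphosphoryl)nonanoic acid | CCCCCCCC(C(=O)O)P(=O)(OCC)OCC
F11 | step 4 | 2-(diethoxyphosphoryl)nonanoyl chloride | CCCCCCCC(C(=O)Cl)P(=O)(OCC)OCC
F12 | step 4 | diethyl (1-diazo-2-oxodecan-3-yl)phosphonate | CCCCCCCC(C(=O)C=[N+]=[N-])P(=O)(OCC)OCC
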